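## The problem

Isogmelinol is a 3a-hydroxylated furo[3,4-c]furan. The numbering used here is: aryl-bearing carbons C1 and C4, ring oxygens O2 and O5, methylene carbons C3 and C6, carbinol bridgehead C3a and CH bridgehead C6a. Ring A is C1–O2–C3–C3a–C6a and ring B is C3a–C4–O5–C6–C6a; the rings are cis-fused along C3a–C6a. Four contiguous stereocentres, (1S,3aS,4R,6aR), have to be set, with both 3,4-dimethoxyphenyl groups on the convex (exo) face and the C3a hydroxyl cis to H-6a. C3a is a fully substituted carbinol bonded directly to the benzylic C4, which excludes most aldol-type closures of ring B. The stereocentres depend on each other: C1 and C6a (trans on ring A) can be set together in an open-chain precursor, C6a then dictates C3a through the ring fusion, and the folded bicycle can direct C4. Both benzylic C–O bonds ionise under acid, the veratryl rings are sensitive to oxidants and electrophiles, and any ring A ketone on the way is a β,β'-dialkoxy ketone that eliminates under base. The feature that opens the synthesis is that C4 lies δ to C3a through C6a–C6–O5, with oxygen in the γ position. If C3a is a ketone carbon, its excited carbonyl can take a benzylic hydrogen from a C4H2 group, and the 1,5-biradical closes ring B while it creates the carbinol.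

## Retrosynthesis

**C3a–C4 (ring B).** Cutting this bond turns target 19 into ring A ketone 17, an isomer of the target with one ring and two stereocentres fewer. Cutting C4–O5 or an aryl–carbon bond instead would require the tertiary alcohol to be made early and carried protected. This cut makes the carbinol in the last step, so it needs no protecting group, and the acid-sensitive bicycle is formed under neutral conditions. The forward reaction must abstract the C4 hydrogen selectively, close the ring on the C6 face of C3a, and place the C4 aryl group exo.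

**O2–C3 (ring A).** Ketone 17 is opened at the ether bond next to the carbonyl to give hydroxy diazoketone 16. Ring closures through enolates (Claisen or Michael type) would expose C1 to reversible β-elimination and re-addition. A carbenoid O–H insertion is neutral and leaves C1 and C6a as they are. The forward reaction must prefer the hydroxyl over the ether oxygen O5 and the arenes.

**C3–C3a (one-carbon homologation).** The diazomethyl carbon of 16 is removed to give a carboxylic acid. Because activation of the acid needs the benzylic hydroxyl masked, 16 is derived from silyl ether 15 and this from acid 13. The silyl ether also blocks retro-aldol cleavage when the auxiliary is removed from 11.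

**C1–C6a (aldol).** Imide 11 is the silyl ether of aldol adduct 10, which is cut into imide 7 and veratraldehyde 8. This single C–C bond formation sets both C1 and C6a, and 8 is non-enolisable. An anti-selective aldol gives the trans relationship of ring A directly. A syn-selective aldol would leave C6a to be corrected at the base-sensitive ketone stage. The forward reaction must be anti-selective, with the (2R,3S) absolute sense, and must not expel the β-alkoxy group.

**N–acyl and O5–C6.** Imide 7 comes from acid 4 and auxiliary 5, and acid 4 from alcohol 1 and acrylate 2 by conjugate addition through ester 3. The second aryl group (the future C4 aryl) thus enters at the outset as a benzyl ether that survives every later step and supplies the hydrogen for the key step.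

## Roads not taken

**Alternative 1:** The cut is at both aryl–carbon bonds (C1–aryl and C4–aryl), with the bicycle left intact.
- Forward key step: a Lewis acid (SnCl4 or BF3·OEt2) ionises the bis(lactol acetate) A1 of the silyl-protected core to oxocarbenium ions at C1 and C4. Two molecules of veratrole A2 attack para to a methoxy group and give O-triethylsilyl isogmelinol A3, one desilylation away from 19.
- Merits: it is the most convergent plan, both aryl groups come from the simplest arene, attack on the convex face of the bicycle leads to the exo,exo arrangement, and no photochemistry is needed.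
- Weak points: the key step forms no ring and no core stereocentre, so the enantiopure carbinol-bearing bicycle still has to be made in the synthesis of A1. The cation at C4 sits next to the silyloxy-bearing C3a and is inductively destabilised, so the second arylation is slow. A3 holds two electron-rich benzylic ethers that the same Lewis acid can reionise in the presence of excess A2, which leads to ring opening and diarylmethanes.
- Comparison: this road is better in convergence and in avoiding a photoreactor. The chosen plan sets against it that its key step builds ring B and the carbinol together from a ketone reached by eight conventional steps, and that the product never meets a Lewis acid.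

**Alternative 2:** The cut is at C4–O5 and O5–C6; the ring B oxygen is inserted last.
- Forward key step: a [2+2] cycloaddition of (3,4-dimethoxyphenyl)ketene A4 with silyl enol ether A5 would give cyclobutanone A6. Buffered mCPBA then adds to the C6 carbonyl and the benzylic C4 migrates to oxygen with retention (Baeyer–Villiger), giving lactone A7.
- Merits: ring strain drives the oxidation, migration occurs with retention, and the cycloaddition forms C3a–C4, C6–C6a and the oxygenated quaternary carbon in one thermal step.
- Weak points: ketene cycloadditions tend to place the larger ketene substituent on the concave face, which would put the C4 aryl group endo, and the oxidation retains it. The competition between migration of C4 (benzylic, but attached to the electron-poor silyloxy carbon) and C6a is not settled by the structure. A peracid meets two veratryl rings. After the key step the lactone carbonyl must be reduced to a methylene group in two steps and the silyl group removed.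
- Comparison: this road is entirely thermal and its oxidation is more predictable than a photoreaction, which is a real advantage on scale. The chosen plan sets against it the direct exo placement at C4 and an end game without redox adjustment or protecting group.

**Alternative 3:** The cut is at C6a–C1; ring A is closed last on a ring B lactone.
- Forward key step: Rh2(OAc)4 (divalent rhodium) decomposes α-diazo lactone A8, and the carbenoid at C6a inserts into the benzylic ether C–H bond at C1 (1,5-insertion) to give lactone A9.
- Merits: C–H insertion next to an ether oxygen is among the most dependable carbenoid reactions, it is catalytic and thermal, the cis fusion is enforced, and the catalyst ligands can be varied.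
- Weak points: A8 must already contain the protected tertiary carbinol C3a and C4 in the correct relative configuration, so the hardest stereocentre has to be made by other means. No element of the substrate secures the orientation of the aryl group at the new C1 centre. Ylide formation at the ether oxygen and attack on the arenes compete. Two reduction steps and a desilylation follow.
- Comparison: as a bond-forming event the insertion is at least as reliable as the photocyclisation and easier to scale, so this road is better in that respect. The chosen plan sets against it that the carbinol is created by the key step itself and that 19 comes out of the key step directly.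

Key step: step 9

Assumption: the magnesium-catalysed anti-aldol of step 3 is taken to follow the chelated Z-enolate model of N-acyl oxazolidinones, so that the (S)-configured auxiliary delivers the (2R,3S) adduct.

## Route

Step 1
Reactants: 1 3,4-dimethoxybenzyl alcohol; 2 methyl acrylate
Product: 4 3-[(3,4-dimethoxybenzyl)oxy]propanoic acid, via methyl ester 3 (not isolated)
Conditions: NaH (0.1 equiv), THF, 0 °C → rt; then LiOH, H2O/MeOH, rt; aq. HCl to pH 3
Reagents that add atoms: lithium hydroxide, [Li+].[OH-]
Why: Base-catalysed oxa-Michael addition of the benzylic alkoxide to the acrylate, then ester saponification in the same flask; the hydrolysis also returns any transesterified material to 4, which is purified by acid–base extraction.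

Step 2
Reactants: 4 3-[(3,4-dimethoxybenzyl)oxy]propanoic acid; 5 (S)-4-benzyl-1,3-oxazolidin-2-one
Product: 7 (4S)-4-benzyl-3-{3-[(3,4-dimethoxybenzyl)oxy]propanoyl}-1,3-oxazolidin-2-one, via mixed pivalic anhydride 6 (not isolated)
Conditions: PivCl, Et3N, THF, −20 °C; then LiCl, 5, −20 °C → rt
Reagents that add atoms: none
Why: N-Acylation of the oxazolidinone through the mixed pivalic anhydride with LiCl/Et3N activation; attack occurs at the less hindered acyl group and no strong base meets the β-alkoxy acid.

Step 3
Reactants: 7 (4S)-4-benzyl-3-{3-[(3,4-dimethoxybenzyl)oxy]propanoyl}-1,3-oxazolidin-2-one; 8 veratraldehyde (3,4-dimethoxybenzaldehyde)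
Product: 10 (4S)-4-benzyl-3-[(2R,3S)-2-{[(3,4-dimethoxybenzyl)oxy]methyl}-3-(3,4-dimethoxyphenyl)-3-hydroxypropanoyl]-1,3-oxazolidin-2-one (anti), via trimethylsilyl ether 9 (not isolated)
Conditions: MgCl2 (0.2 equiv), Et3N, Me3SiCl, EtOAc, rt; then 1 M HCl, THF, 0 °C
Reagents that add atoms: none
Why: Magnesium-halide-catalysed direct anti-aldol addition of an N-acyl oxazolidinone to a non-enolisable aromatic aldehyde; the chelated Z-enolate is attacked on the face opposite the benzyl group through a boat-like transition state, which sets C2 (R) and C3 (S), the future C6a and C1. Silylation of the aldolate by Me3SiCl makes the addition irreversible and releases the catalyst.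

Step 4
Reactants: 10 (4S)-4-benzyl-3-[(2R,3S)-2-{[(3,4-dimethoxybenzyl)oxy]methyl}-3-(3,4-dimethoxyphenyl)-3-hydroxypropanoyl]-1,3-oxazolidin-2-one
Product: 11 (4S)-4-benzyl-3-[(2R,3S)-2-{[(3,4-dimethoxybenzyl)oxy]methyl}-3-(3,4-dimethoxyphenyl)-3-(triethylsilyloxy)propanoyl]-1,3-oxazolidin-2-one
Conditions: Et3SiOTf, 2,6-lutidine, CH2Cl2, −78 → 0 °C
Reagents that add atoms: triethylsilyl trifluoromethanesulfonate, CC[Si](CC)(CC)OS(=O)(=O)C(F)(F)F
Why: Silyl ether formation on a hindered secondary alcohol with a silyl triflate and a hindered base; the ether blocks retro-aldol cleavage in step 5 and keeps the hydroxyl out of the carboxyl activation in step 6.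

Step 5
Reactants: 11 (4S)-4-benzyl-3-[(2R,3S)-2-{[(3,4-dimethoxybenzyl)oxy]methyl}-3-(3,4-dimethoxyphenyl)-3-(triethylsilyloxy)propanoyl]-1,3-oxazolidin-2-one
Product: 13 (2R,3S)-2-{[(3,4-dimethoxybenzyl)oxy]methyl}-3-(3,4-dimethoxyphenyl)-3-(triethylsilyloxy)propanoic acid, via peroxy acid 12 (not isolated)
Conditions: LiOH, H2O2, THF/H2O, 0 °C; then Na2SO3; aq. HCl to pH 4
Reagents that add atoms: hydrogen peroxide, OO
Why: Hydroperoxide cleavage of the N-acyl oxazolidinone at the exocyclic carbonyl, then sulfite reduction of the peroxy acid; the weakly basic nucleophile leaves the α-stereocentre and the β-alkoxy groups untouched and returns the auxiliary.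

Step 6
Reactants: 13 (2R,3S)-2-{[(3,4-dimethoxybenzyl)oxy]methyl}-3-(3,4-dimethoxyphenyl)-3-(triethylsilyloxy)propanoic acid
Product: 15 (3R,4S)-1-diazo-3-{[(3,4-dimethoxybenzyl)oxy]methyl}-4-(3,4-dimethoxyphenyl)-4-(triethylsilyloxy)butan-2-one, via mixed carbonic anhydride 14 (not isolated)
Conditions: i-BuOCOCl, N-methylmorpholine, THF, −15 °C; then CH2N2, Et2O, 0 °C → rt
Reagents that add atoms: diazomethane, C=[N+]=[N-]
Why: Acylation of diazomethane by a mixed carbonic anhydride (the first stage of an Arndt–Eistert sequence); no acid chloride or HCl is involved, so the benzyl ether and the silyl ether survive.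

Step 7
Reactants: 15 (3R,4S)-1-diazo-3-{[(3,4-dimethoxybenzyl)oxy]methyl}-4-(3,4-dimethoxyphenyl)-4-(triethylsilyloxy)butan-2-one
Product: 16 (3R,4S)-1-diazo-3-{[(3,4-dimethoxybenzyl)oxy]methyl}-4-(3,4-dimethoxyphenyl)-4-hydroxybutan-2-one
Conditions: Bu4NF, AcOH, THF, 0 °C
Reagents that add atoms: none
Why: Fluoride-mediated desilylation buffered with acetic acid; the buffer keeps the medium too weakly basic for retro-aldol cleavage or β-elimination and is too weak an acid to protonate the diazoketone at 0 °C.

Step 8
Reactants: 16 (3R,4S)-1-diazo-3-{[(3,4-dimethoxybenzyl)oxy]methyl}-4-(3,4-dimethoxyphenyl)-4-hydroxybutan-2-one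
Product: 17 (4R,5S)-5-(3,4-dimethoxyphenyl)-4-{[(3,4-dimethoxybenzyl)oxy]methyl}oxolan-3-one (4,5-trans)
Conditions: Rh2(OAc)4 (1 mol%), CH2Cl2, rt, slow addition of 16
Reagents that add atoms: none
Why: Rhodium-carbenoid intramolecular O–H insertion of a β-hydroxy diazoketone, closing the five-membered oxolan-3-one (O2–C3 bond); it runs without acid or base, so the base-sensitive β,β'-dialkoxy ketone and its trans configuration are kept. The proton shift makes O–H insertion irreversible, whereas ylide formation at the ether oxygen O5 is reversible.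

Step 9
Reactants: 17 (4R,5S)-5-(3,4-dimethoxyphenyl)-4-{[(3,4-dimethoxybenzyl)oxy]methyl}oxolan-3-one
Product: 19 isogmelinol, (1S,3aS,4R,6aR)-1,4-bis(3,4-dimethoxyphenyl)tetrahydro-1H,3H-furo[3,4-c]furan-3a(4H)-ol, via 1,5-biradical 18 (not isolated)
Conditions: hν (medium-pressure Hg lamp, Pyrex filter, λ > 300 nm), degassed benzene (0.005 M), rt
Reagents that add atoms: none
Why: This is a Norrish–Yang photocyclisation, the known conversion of β-alkoxy ketones into tetrahydrofuran-3-ols, which has been applied to 4-(arylmethoxymethyl)oxolan-3-ones to give 3a-hydroxy furofurans. After n,π* excitation the C3a carbonyl oxygen takes a hydrogen from C4 by 1,6-transfer through a seven-membered transition state, giving 1,5-biradical 18 with a ketyl radical at C3a and a benzylic α-alkoxy radical at C4. Ring B closes by radical–radical coupling of this 1,5-biradical to a five-membered ring, which forms the C3a–C4 bond. At C3a the tether is anchored at C6a, so C4 can reach only the face of C3a that carries C6; this places the hydroxyl cis to H-6a and enforces the cis fusion. At C4 the aryl group should take the exo position, because the endo orientation would push it under ring A against C3 whereas the exo orientation meets only the hydroxyl; C1 is remote and untouched. The step needs δ-hydrogen abstraction to win over α-cleavage and other abstractions: the atom γ to the carbonyl on the side chain is O5, so Norrish type 2 cleavage is not available, the C4–H bond is weakened by both the aryl group and O5, and the remaining hydrogens are on the ring or aromatic and out of reach. Pyrex-filtered light addresses the long-wavelength ketone absorption and limits α-cleavage, and high dilution in degassed benzene suppresses bimolecular reduction and trapping of 18 by oxygen.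

## Compound list

1 | 3,4-dimethoxybenzyl alcohol | COc1ccc(CO)cc1OC | starting material
2 | methyl acrylate | C=CC(=O)OC | starting material
3 | methyl 3-[(3,4-dimethoxybenzyl)oxy]propanoate | COC(=O)CCOCc1ccc(OC)c(OC)c1 | intermediate (not isolated)
4 | 3-[(3,4-dimethoxybenzyl)oxy]propanoic acid | OC(=O)CCOCc1ccc(OC)c(OC)c1 | intermediate
5 | (S)-4-benzyl-1,3-oxazolidin-2-one | O=C1N[C@@H](Cc2ccccc2)CO1 | starting material
6 | 3-[(3,4-dimethoxybenzyl)oxy]propanoic pivalic anhydride | COc1ccc(COCCC(=O)OC(=O)C(C)(C)C)cc1OC | intermediate (not isolated)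
7 | (4S)-4-benzyl-3-{3-[(3,4-dimethoxybenzyl)oxy]propanoyl}-1,3-oxazolidin-2-one | COc1ccc(COCCC(=O)N2[C@@H](Cc3ccccc3)COC2=O)cc1OC | intermediate
8 | veratraldehyde | COc1ccc(C=O)cc1OC | starting material
9 | trimethylsilyl ether of 10, (2R,3S) | COc1ccc([C@@H](O[Si](C)(C)C)[C@@H](COCc2ccc(OC)c(OC)c2)C(=O)N2[C@@H](Cc3ccccc3)COC2=O)cc1OC | intermediate (not isolated)
10 | (4S)-4-benzyl-3-[(2R,3S)-2-{[(3,4-dimethoxybenzyl)oxy]methyl}-3-(3,4-dimethoxyphenyl)-3-hydroxypropanoyl]-1,3-oxazolidin-2-one | COc1ccc([C@@H](O)[C@@H](COCc2ccc(OC)c(OC)c2)C(=O)N2[C@@H](Cc3ccccc3)COC2=O)cc1OC | intermediate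
11 | (4S)-4-benzyl-3-[(2R,3S)-2-{[(3,4-dimethoxybenzyl)oxy]methyl}-3-(3,4-dimethoxyphenyl)-3-(triethylsilyloxy)propanoyl]-1,3-oxazolidin-2-one | COc1ccc([C@@H](O[Si](CC)(CC)CC)[C@@H](COCc2ccc(OC)c(OC)c2)C(=O)N2[C@@H](Cc3ccccc3)COC2=O)cc1OC | intermediate
12 | (2R,3S)-2-{[(3,4-dimethoxybenzyl)oxy]methyl}-3-(3,4-dimethoxyphenyl)-3-(triethylsilyloxy)propaneperoxoic acid | COc1ccc([C@@H](O[Si](CC)(CC)CC)[C@@H](COCc2ccc(OC)c(OC)c2)C(=O)OO)cc1OC | intermediate (not isolated)
13 | (2R,3S)-2-{[(3,4-dimethoxybenzyl)oxy]methyl}-3-(3,4-dimethoxyphenyl)-3-(triethylsilyloxy)propanoic acid | COc1ccc([C@@H](O[Si](CC)(CC)CC)[C@@H](COCc2ccc(OC)c(OC)c2)C(=O)O)cc1OC | intermediate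
14 | mixed anhydride of 13 with isobutyl hydrogen carbonate | COc1ccc([C@@H](O[Si](CC)(CC)CC)[C@@H](COCc2ccc(OC)c(OC)c2)C(=O)OC(=O)OCC(C)C)cc1OC | intermediate (not isolated)
15 | (3R,4S)-1-diazo-3-{[(3,4-dimethoxybenzyl)oxy]methyl}-4-(3,4-dimethoxyphenyl)-4-(triethylsilyloxy)butan-2-one | COc1ccc([C@@H](O[Si](CC)(CC)CC)[C@@H](COCc2ccc(OC)c(OC)c2)C(=O)C=[N+]=[N-])cc1OC | intermediate
16 | (3R,4S)-1-diazo-3-{[(3,4-dimethoxybenzyl)oxy]methyl}-4-(3,4-dimethoxyphenyl)-4-hydroxybutan-2-one | COc1ccc([C@@H](O)[C@@H](COCc2ccc(OC)c(OC)c2)C(=O)C=[N+]=[N-])cc1OC | intermediate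
17 | (4R,5S)-5-(3,4-dimethoxyphenyl)-4-{[(3,4-dimethoxybenzyl)oxy]methyl}oxolan-3-one | COc1ccc([C@H]2OCC(=O)[C@@H]2COCc2ccc(OC)c(OC)c2)cc1OC | intermediate
18 | 1,5-biradical (ketyl radical at C3a, benzylic α-alkoxy radical at C4) | COc1ccc([C@H]2OC[C](O)[C@@H]2CO[CH]c2ccc(OC)c(OC)c2)cc1OC | intermediate (not isolated)
19 | isogmelinol, (1S,3aS,4R,6aR)-1,4-bis(3,4-dimethoxyphenyl)tetrahydro-1H,3H-furo[3,4-c]furan-3a(4H)-ol | COc1ccc([C@H]2OC[C@]3(O)[C@@H](c4ccc(OC)c(OC)c4)OC[C@H]23)cc1OC | target

## Step count and risks

Total step count: 9. Longest linear sequence: 9 steps (from 1 and 2 to 19); 5 and 8 are purchased.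

**Step 9 (key step).**
- What may go wrong: the biradical may close with incomplete exo selectivity at C4. Part of the excited ketone may be lost to α-cleavage (Norrish type 1), because ring ketones with an α-oxygen cleave readily. The veratryl groups may quench the excited state by charge transfer.
- Fallback: C4 is put under thermodynamic instead of kinetic control. Setting out from 17, the irradiation is run to partial conversion and unchanged 17 is recycled. The cyclised material, including the C4 epimer (1S,3aS,4S,6aR)-1,4-bis(3,4-dimethoxyphenyl)tetrahydro-1H,3H-furo[3,4-c]furan-3a(4H)-ol F1, is treated with a catalytic amount of camphorsulfonic acid in CH2Cl2 at room temperature. Reversible ionisation of the benzylic C4–O5 bond to a methoxy-stabilised cation and reclosure, an epimerisation known for this lignan family, lets the aryl group reach the exo position, and the route is rejoined at 19.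
- Limit of the fallback: C1 can ionise in the same way, so an equilibrium mixture is expected; 19 would be separated and the remainder resubmitted.

**Step 3 (anti-aldol).**
- What may go wrong: the 3,4-dimethoxybenzyloxy group may be lost by β-elimination from the magnesium enolate at room temperature. The anti selectivity may erode because the α-substituent is an alkoxymethyl group and not a methyl group.
- Fallback: only C1 is fixed in the aldol, and C6a is corrected later by equilibration. Setting out from 7 and 8, the dibutylboron Z-enolate (Bu2BOTf, i-Pr2NEt, CH2Cl2, −78 °C) is a covalent enolate made and consumed at low temperature. By the boron-mediated syn-aldol it should give (4S)-4-benzyl-3-[(2S,3S)-2-{[(3,4-dimethoxybenzyl)oxy]methyl}-3-(3,4-dimethoxyphenyl)-3-hydroxypropanoyl]-1,3-oxazolidin-2-one F2, which has the correct carbinol configuration.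
- F2 is taken through the operations of steps 4 to 8:
  - silylation to the triethylsilyl ether F3;
  - hydroperoxide cleavage through the peroxy acid F4 to the (2S,3S) acid F5;
  - activation as the mixed carbonic anhydride F6 and reaction with diazomethane to the (3S,4S) silyloxy diazoketone F7;
  - buffered desilylation to the (3S,4S) hydroxy diazoketone F8;
  - Rh2(OAc)4-catalysed O–H insertion to the cis ketone (4S,5S)-5-(3,4-dimethoxyphenyl)-4-{[(3,4-dimethoxybenzyl)oxy]methyl}oxolan-3-one F9.
- C4 of F9 is α to the carbonyl, and brief exposure to a catalytic amount of Et3N in CH2Cl2 should epimerise it to the more stable trans isomer, which is 17, where the route is rejoined.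

**Step 8 (O–H insertion).**
- What may go wrong: the carbenoid may be diverted from the hydroxyl to the ether oxygen O5 (five-membered oxonium ylide, then 1,2-shift of the dimethoxybenzyl group) or to the electron-rich aryl ring on C1 (Buchner-type addition). Both lie as close to the carbenoid carbon as the hydroxyl does.
- Fallback: ring A is closed by SN2 etherification instead of carbenoid insertion. Setting out from 15, one equivalent of anhydrous HCl in Et2O at −20 °C converts the diazoketone into the chloromethyl ketone (3R,4S)-1-chloro-3-{[(3,4-dimethoxybenzyl)oxy]methyl}-4-(3,4-dimethoxyphenyl)-4-(triethylsilyloxy)butan-2-one F10. Buffered fluoride (Bu4NF, AcOH, THF) frees the hydroxyl to give (3R,4S)-1-chloro-3-{[(3,4-dimethoxybenzyl)oxy]methyl}-4-(3,4-dimethoxyphenyl)-4-hydroxybutan-2-one F11. Ag2O in CH2Cl2 then closes the ring by intramolecular Williamson etherification at the activated α-keto carbon, and the route is rejoined at 17.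

## Further compounds

F1 | step 9 | (1S,3aS,4S,6aR)-1,4-bis(3,4-dimethoxyphenyl)tetrahydro-1H,3H-furo[3,4-c]furan-3a(4H)-ol (C4 epimer of 19) | COc1ccc([C@H]2OC[C@]3(O)[C@H](c4ccc(OC)c(OC)c4)OC[C@H]23)cc1OC
F2 | step 3 | (4S)-4-benzyl-3-[(2S,3S)-2-{[(3,4-dimethoxybenzyl)oxy]methyl}-3-(3,4-dimethoxyphenyl)-3-hydroxypropanoyl]-1,3-oxazolidin-2-one | COc1ccc([C@@H](O)[C@H](COCc2ccc(OC)c(OC)c2)C(=O)N2[C@@H](Cc3ccccc3)COC2=O)cc1OC
F3 | step 3 | triethylsilyl ether of F2 | COc1ccc([C@@H](O[Si](CC)(CC)CC)[C@H](COCc2ccc(OC)c(OC)c2)C(=O)N2[C@@H](Cc3ccccc3)COC2=O)cc1OC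
F4 | step 3 | (2S,3S)-2-{[(3,4-dimethoxybenzyl)oxy]methyl}-3-(3,4-dimethoxyphenyl)-3-(triethylsilyloxy)propaneperoxoic acid | COc1ccc([C@@H](O[Si](CC)(CC)CC)[C@H](COCc2ccc(OC)c(OC)c2)C(=O)OO)cc1OC
F5 | step 3 | (2S,3S)-2-{[(3,4-dimethoxybenzyl)oxy]methyl}-3-(3,4-dimethoxyphenyl)-3-(triethylsilyloxy)propanoic acid | COc1ccc([C@@H](O[Si](CC)(CC)CC)[C@H](COCc2ccc(OC)c(OC)c2)C(=O)O)cc1OC
F6 | step 3 | mixed anhydride of F5 with isobutyl hydrogen carbonate | COc1ccc([C@@H](O[Si](CC)(CC)CC)[C@H](COCc2ccc(OC)c(OC)c2)C(=O)OC(=O)OCC(C)C)cc1OC
F7 | step 3 | (3S,4S)-1-diazo-3-{[(3,4-dimethoxybenzyl)oxy]methyl}-4-(3,4-dimethoxyphenyl)-4-(triethylsilyloxy)butan-2-one | COc1ccc([C@@H](O[Si](CC)(CC)CC)[C@H](COCc2ccc(OC)c(OC)c2)C(=O)C=[N+]=[N-])cc1OC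
F8 | step 3 | (3S,4S)-1-diazo-3-{[(3,4-dimethoxybenzyl)oxy]methyl}-4-(3,4-dimethoxyphenyl)-4-hydroxybutan-2-one | COc1ccc([C@@H](O)[C@H](COCc2ccc(OC)c(OC)c2)C(=O)C=[N+]=[N-])cc1OC
F9 | step 3 | (4S,5S)-5-(3,4-dimethoxyphenyl)-4-{[(3,4-dimethoxybenzyl)oxy]methyl}oxolan-3-one (4,5-cis) | COc1ccc([C@H]2OCC(=O)[C@H]2COCc2ccc(OC)c(OC)c2)cc1OC
F10 | step 8 | (3R,4S)-1-chloro-3-{[(3,4-dimethoxybenzyl)oxy]methyl}-4-(3,4-dimethoxyphenyl)-4-(triethylsilyloxy)butan-2-one | COc1ccc([C@@H](O[Si](CC)(CC)CC)[C@@H](COCc2ccc(OC)c(OC)c2)C(=O)CCl)cc1OC
F11 | step 8 | (3R,4S)-1-chloro-3-{[(3,4-dimethoxybenzyl)oxy]methyl}-4-(3,4-dimethoxyphenyl)-4-hydroxybutan-2-one | COc1ccc([C@@H](O)[C@@H](COCc2ccc(OC)c(OC)c2)C(=O)CCl)cc1OC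
A1 | alternative 1 | 3a-(triethylsilyloxy)tetrahydro-1H,3H-furo[3,4-c]furan-1,4-diyl diacetate (bis(lactol acetate), anomeric mixture) | CC(=O)OC1OC[C@]2(O[Si](CC)(CC)CC)C(OC(C)=O)OC[C@H]12
A2 | alternative 1 | veratrole (1,2-dimethoxybenzene) | COc1ccccc1OC
A3 | alternative 1 | O-triethylsilyl isogmelinol | COc1ccc([C@H]2OC[C@]3(O[Si](CC)(CC)CC)[C@@H](c4ccc(OC)c(OC)c4)OC[C@H]23)cc1OC
A4 | alternative 2 | (3,4-dimethoxyphenyl)ketene | COc1ccc(C=C=O)cc1OC
A5 | alternative 2 | tert-butyl{[(5S)-5-(3,4-dimethoxyphenyl)-2,5-dihydrofuran-3-yl]oxy}dimethylsilane | COc1ccc([C@H]2OCC(O[Si](C)(C)C(C)(C)C)=C2)cc1OC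
A6 | alternative 2 | 1-(tert-butyldimethylsilyloxy)-4,7-bis(3,4-dimethoxyphenyl)-3-oxabicyclo[3.2.0]heptan-6-one (cyclobutanone) | COc1ccc([C@H]2OC[C@]3(O[Si](C)(C)C(C)(C)C)[C@@H](c4ccc(OC)c(OC)c4)C(=O)[C@H]23)cc1OC
A7 | alternative 2 | C6 lactone of O-tert-butyldimethylsilyl isogmelinol | COc1ccc([C@H]2OC[C@]3(O[Si](C)(C)C(C)(C)C)[C@@H](c4ccc(OC)c(OC)c4)OC(=O)[C@H]23)cc1OC
A8 | alternative 3 | 3-diazo-4-{[(3,4-dimethoxybenzyl)oxy]methyl}-5-(3,4-dimethoxyphenyl)-4-(triethylsilyloxy)oxolan-2-one | COc1ccc(COC[C@]2(O[Si](CC)(CC)CC)[C@@H](c3ccc(OC)c(OC)c3)OC(=O)C2=[N+]=[N-])cc1OC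
A9 | alternative 3 | C6 lactone of O-triethylsilyl isogmelinol | COc1ccc([C@H]2OC[C@]3(O[Si](CC)(CC)CC)[C@@H](c4ccc(OC)c(OC)c4)OC(=O)[C@H]23)cc1OC
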